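**Plan**
- Retrosynthesis: once the three N-protecting groups are removed, the only skeletal cut is the biaryl bond between imidazole C2 and C3 of the bromine-free indole. The remaining 4-(6-bromoindol-3-yl)imidazole is opened across the imidazole ring to a 3-chloroacetylindole and formamidine, then cut at the indole C3–acyl bond.
- Enabling feature: imidazole C2 is the only carbon lying between two ring nitrogens, so its C–H is the most acidic one in the protected bromoindolyl-imidazole. The bond it forms to indole C3 is remote from the C6–Br bond, which travels on the nucleophile.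
- Forward: 6-bromoindole is chloroacetylated at C3, the imidazole ring is closed by condensation with formamidine acetate (the only ring built), and the nitrogens are protected with SEM and TIPS. Indole is iodinated at C3 and Boc-protected. The halves are joined by magnesiation, zincation and Negishi coupling; fluoride and then acid remove the protecting groups.
- Stereochemistry: the target is achiral and has no stereocentre; only site selectivity and chemoselectivity need control.

Key step: step 7

Remark: SEM = [2-(trimethylsilyl)ethoxy]methyl, TIPS = triisopropylsilyl. Alkylation of the imidazolide of 5 is assumed to occur at the ring nitrogen remote from the indolyl group (1,4-isomer 6). The 1,5-isomer has the same skeleton and would converge on the same target after deprotection.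

**Route**

Step 1
Reactants: 1 6-bromoindole; 2 chloroacetyl chloride
Product: 3 2-chloro-1-(6-bromo-1H-indol-3-yl)ethanone
Conditions: pyridine (1.1 equiv), toluene, 60 °C
Reagents that add atoms: none
Why: Friedel–Crafts-type acylation of the unprotected indole at its enamine-like C3, the most nucleophilic carbon, with pyridine taking up the HCl, while the aryl bromide and the alkyl chloride are inert under these conditions.

Step 2
Reactants: 3 2-chloro-1-(6-bromo-1H-indol-3-yl)ethanone; 4 formamidine acetate
Product: 5 4-(6-bromo-1H-indol-3-yl)-1H-imidazole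
Conditions: HC(=NH)NH2·AcOH (4 equiv), liquid NH3, sealed vessel, rt to 45 °C
Reagents that add atoms: none
Why: amidine–α-halo ketone imidazole synthesis, in which formamidine, set free from its acetate by ammonia, supplies N1, C2 and N3 in one piece by N-alkylation at the CH2Cl carbon and condensation at the ketone, and loss of water aromatises the ring with the indolyl group at C4 and C2 left unsubstituted.

Step 3
Reactants: 5 4-(6-bromo-1H-indol-3-yl)-1H-imidazole
Product: 6 4-(6-bromo-1H-indol-3-yl)-1-{[2-(trimethylsilyl)ethoxy]methyl}imidazole
Conditions: NaH (1.0 equiv), THF, 0 °C; then SEMCl (1.0 equiv), 0 °C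
Reagents that add atoms: 2-(trimethylsilyl)ethoxymethyl chloride (SEMCl), C[Si](C)(C)CCOCCl
Why: N-alkylation of the imidazolide, since one equivalent of NaH should remove the more acidic imidazole N–H ahead of the indole N–H and the reactive chloromethyl ether should attack the nitrogen remote from the bulky indolyl substituent.

Step 4
Reactants: 6 4-(6-bromo-1H-indol-3-yl)-1-{[2-(trimethylsilyl)ethoxy]methyl}imidazole
Product: 7 4-[6-bromo-1-(triisopropylsilyl)indol-3-yl]-1-{[2-(trimethylsilyl)ethoxy]methyl}imidazole
Conditions: NaH (1.2 equiv), THF, 0 °C; then TIPSCl, 0 °C to rt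
Reagents that add atoms: triisopropylsilyl chloride (TIPSCl), CC(C)[Si](Cl)(C(C)C)C(C)C
Why: N-silylation of the sodium indolide at the only N–H left, which installs a group that withstands amide bases and sterically shields indole C2 from later metalation.

Step 5
Reactants: 8 indole
Product: 9 3-iodo-1H-indole
Conditions: I2 (1.05 equiv), KOH (2.5 equiv), DMF, rt; used crude at once
Reagents that add atoms: iodine, II
Why: electrophilic iodination of the indolyl anion at C3, the standard entry to 3-iodoindoles, with the labile product taken on without storage.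

Step 6
Reactants: 9 3-iodo-1H-indole
Product: 10 tert-butyl 3-iodoindole-1-carboxylate
Conditions: Boc2O (1.2 equiv), DMAP (cat.), CH2Cl2, rt
Reagents that add atoms: di-tert-butyl dicarbonate (Boc2O), CC(C)(C)OC(=O)OC(=O)OC(C)(C)C
Why: DMAP-catalysed N-acylation with Boc2O, which stabilises the iodoindole and lowers the electron density of the ring so that the carbon–iodine bond adds readily to palladium.

Step 7
Reactants: 7 4-[6-bromo-1-(triisopropylsilyl)indol-3-yl]-1-{[2-(trimethylsilyl)ethoxy]methyl}imidazole; 10 tert-butyl 3-iodoindole-1-carboxylate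
Product: 13 tert-butyl 3-{4-[6-bromo-1-(triisopropylsilyl)indol-3-yl]-1-{[2-(trimethylsilyl)ethoxy]methyl}imidazol-2-yl}indole-1-carboxylate, via imidazol-2-ylmagnesium chloride 11 (not isolated), via imidazol-2-ylzinc chloride 12 (not isolated)
Conditions: TMPMgCl·LiCl (1.2 equiv), THF, −20 to 0 °C; ZnCl2 (1.3 equiv), 0 °C to rt; then 10 (1.0 equiv), Pd(PPh3)4 (5 mol %), rt to 50 °C
Reagents that add atoms: none
Why: The hindered amide base TMPMgCl·LiCl should remove the imidazole C2 proton, helped by chelation to the SEM oxygen, to give Grignard reagent 11, and ZnCl2 converts this into the milder zinc reagent 12, which leaves the carbamate of 10 alone. Zerovalent palladium adds to the carbon–iodine bond of 10, the imidazolyl group passes from zinc to divalent palladium, and reductive elimination joins imidazole C2 to indole C3. The closest known reaction type is the directed magnesiation of N-protected azoles with TMP–magnesium bases followed by Negishi coupling with aryl iodides. No ring is closed and no stereocentre is formed; one carbon–carbon bond links two existing rings. Metalation must occur only at imidazole C2, which is secured by the acidity of the C–H between two nitrogens, by the TIPS group blocking indole C2, and by the fact that an amide base deprotonates but does not exchange an aryl bromide. Palladium must take the iodide and not the bromide, which is secured because the electron-rich C6–Br bond sits on the nucleophile and adds far more slowly than the iodide with PPh3 ligands at or below 50 °C.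

Step 8
Reactants: 13 tert-butyl 3-{4-[6-bromo-1-(triisopropylsilyl)indol-3-yl]-1-{[2-(trimethylsilyl)ethoxy]methyl}imidazol-2-yl}indole-1-carboxylate
Product: 14 tert-butyl 3-[4-(6-bromo-1H-indol-3-yl)-1-{[2-(trimethylsilyl)ethoxy]methyl}imidazol-2-yl]indole-1-carboxylate
Conditions: TBAF (1.1 equiv), THF, 0 °C, short reaction time; aqueous work-up
Reagents that add atoms: none
Why: fluoride-induced N-desilylation is fast at 0 °C, a temperature at which the SEM aminal and the Boc carbamate should stay in place, and the lipophilic product can be freed of ammonium salts by chromatography.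

Step 9
Reactants: 14 tert-butyl 3-[4-(6-bromo-1H-indol-3-yl)-1-{[2-(trimethylsilyl)ethoxy]methyl}imidazol-2-yl]indole-1-carboxylate
Product: 15 nortopsentin C (6-bromo-3-[2-(1H-indol-3-yl)-1H-imidazol-4-yl]-1H-indole)
Conditions: 3 M aq. HCl, EtOH, reflux; then aq. NaHCO3
Reagents that add atoms: none
Why: acidolysis, in which HCl cleaves the Boc carbamate with loss of isobutene and CO2 and hydrolyses the N,O-acetal of the SEM group, while protonation of the imidazole deactivates the two C3-substituted indoles toward acid-induced side reactions before neutralisation releases the free base.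

**Compound list**
1 | 6-bromoindole | Brc1ccc2cc[nH]c2c1 | starting material
2 | chloroacetyl chloride | ClCC(Cl)=O | starting material
3 | 2-chloro-1-(6-bromo-1H-indol-3-yl)ethanone | O=C(CCl)c1c[nH]c2cc(Br)ccc12 | intermediate
4 | formamidine acetate (methanimidamide acetate) | CC(=O)O.N=CN | starting material
5 | 4-(6-bromo-1H-indol-3-yl)-1H-imidazole | Brc1ccc2c(-c3c[nH]cn3)c[nH]c2c1 | intermediate
6 | 4-(6-bromo-1H-indol-3-yl)-1-{[2-(trimethylsilyl)ethoxy]methyl}imidazole | Brc1ccc2c(-c3cn(COCC[Si](C)(C)C)cn3)c[nH]c2c1 | intermediate
7 | 4-[6-bromo-1-(triisopropylsilyl)indol-3-yl]-1-{[2-(trimethylsilyl)ethoxy]methyl}imidazole | Brc1ccc2c(-c3cn(COCC[Si](C)(C)C)cn3)cn([Si](C(C)C)(C(C)C)C(C)C)c2c1 | intermediate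
8 | indole | c1ccc2[nH]ccc2c1 | starting material
9 | 3-iodo-1H-indole | Ic1c[nH]c2ccccc12 | intermediate
10 | tert-butyl 3-iodoindole-1-carboxylate | CC(C)(C)OC(=O)n1cc(I)c2ccccc12 | intermediate
11 | {4-[6-bromo-1-(triisopropylsilyl)indol-3-yl]-1-{[2-(trimethylsilyl)ethoxy]methyl}imidazol-2-yl}magnesium chloride (LiCl complex, not isolated) | Brc1ccc2c(-c3cn(COCC[Si](C)(C)C)c([Mg]Cl)n3)cn([Si](C(C)C)(C(C)C)C(C)C)c2c1 | intermediate
12 | {4-[6-bromo-1-(triisopropylsilyl)indol-3-yl]-1-{[2-(trimethylsilyl)ethoxy]methyl}imidazol-2-yl}zinc chloride (not isolated) | Brc1ccc2c(-c3cn(COCC[Si](C)(C)C)c([Zn]Cl)n3)cn([Si](C(C)C)(C(C)C)C(C)C)c2c1 | intermediate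
13 | tert-butyl 3-{4-[6-bromo-1-(triisopropylsilyl)indol-3-yl]-1-{[2-(trimethylsilyl)ethoxy]methyl}imidazol-2-yl}indole-1-carboxylate | Brc1ccc2c(-c3cn(COCC[Si](C)(C)C)c(-c4cn(C(=O)OC(C)(C)C)c5ccccc45)n3)cn([Si](C(C)C)(C(C)C)C(C)C)c2c1 | intermediate
14 | tert-butyl 3-[4-(6-bromo-1H-indol-3-yl)-1-{[2-(trimethylsilyl)ethoxy]methyl}imidazol-2-yl]indole-1-carboxylate | Brc1ccc2c(-c3cn(COCC[Si](C)(C)C)c(-c4cn(C(=O)OC(C)(C)C)c5ccccc45)n3)c[nH]c2c1 | intermediate
15 | nortopsentin C (6-bromo-3-[2-(1H-indol-3-yl)-1H-imidazol-4-yl]-1H-indole) | Brc1ccc2c(-c3c[nH]c(-c4c[nH]c5ccccc45)n3)c[nH]c2c1 | target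

**Step count**
Total steps: 9. Longest linear sequence: 7 steps (steps 1, 2, 3, 4, 7, 8 and 9 from 6-bromoindole); the branch from indole has 2 steps (5 and 6).

**Steps most likely to fail**

Step 7. The hindered 2-imidazolylzinc reagent may transfer to palladium too slowly, so that protodemetalation back to 7, homocoupling of 10 or slow insertion into the C6–Br bond take over. The fallback inverts the polarity of the union. It sets out from 7: deprotonation with LiTMP in THF at −78 °C (a lithium amide deprotonates but does not exchange the aryl bromide) would give the 2-lithioimidazole F1. Quenching with I2 would give 4-[6-bromo-1-(triisopropylsilyl)indol-3-yl]-2-iodo-1-{[2-(trimethylsilyl)ethoxy]methyl}imidazole F2. Suzuki–Miyaura coupling of F2 with commercial tert-butyl 3-(4,4,5,5-tetramethyl-1,3,2-dioxaborolan-2-yl)indole-1-carboxylate, using Pd(PPh3)4 and aqueous Na2CO3 in DME at 80 °C, would form the same C2–C3 bond and come back to the route at 13. The imidazole carbon–iodine bond should add to zerovalent palladium well ahead of the C6–Br bond.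

Step 2. Ammonia may compete with the amidine for the chloromethyl carbon, leading to the amino ketone and its self-condensation, and ring closure onto the deactivated, vinylogous-amide ketone may stall before dehydration. The fallback installs the nitrogens stepwise and closes the ring under acid. It sets out from 3: displacement of chloride with NaN(CHO)2 in MeCN at 80 °C would give N-[2-(6-bromo-1H-indol-3-yl)-2-oxoethyl]-N-formylformamide F3. Catalytic KOH in EtOH at rt would remove one formyl group to give N-[2-(6-bromo-1H-indol-3-yl)-2-oxoethyl]formamide F4. Heating F4 with NH4OAc in AcOH at reflux (Davidson-type cyclocondensation of an α-acylamino ketone) would close the imidazole and come back to the route at 5.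

Step 3. The SEM alkylation may spread over the indole nitrogen or over both imidazole nitrogens. The fallback inverts the order of protection so that SEMCl meets a single N–H. It sets out from 5: NaH (2.2 equiv) and TIPSCl (2.2 equiv) in THF would silylate both nitrogens to give 4-[6-bromo-1-(triisopropylsilyl)indol-3-yl]-1-(triisopropylsilyl)imidazole F5. The N-silylimidazole, by nature a silyl-transfer agent, would be cleaved selectively by stirring with MeOH at rt, leaving 4-[6-bromo-1-(triisopropylsilyl)indol-3-yl]-1H-imidazole F6. NaH and SEMCl in THF would then alkylate the only N–H, away from the very bulky C4 substituent, and come back to the route at 7.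

**Further compounds**
F1 | step 7 | {4-[6-bromo-1-(triisopropylsilyl)indol-3-yl]-1-{[2-(trimethylsilyl)ethoxy]methyl}imidazol-2-yl}lithium | Brc1ccc2c(-c3cn(COCC[Si](C)(C)C)c([Li])n3)cn([Si](C(C)C)(C(C)C)C(C)C)c2c1
F2 | step 7 | 4-[6-bromo-1-(triisopropylsilyl)indol-3-yl]-2-iodo-1-{[2-(trimethylsilyl)ethoxy]methyl}imidazole | Brc1ccc2c(-c3cn(COCC[Si](C)(C)C)c(I)n3)cn([Si](C(C)C)(C(C)C)C(C)C)c2c1
F3 | step 2 | N-[2-(6-bromo-1H-indol-3-yl)-2-oxoethyl]-N-formylformamide | O=CN(C=O)CC(=O)c1c[nH]c2cc(Br)ccc12
F4 | step 2 | N-[2-(6-bromo-1H-indol-3-yl)-2-oxoethyl]formamide | O=CNCC(=O)c1c[nH]c2cc(Br)ccc12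
F5 | step 3 | 4-[6-bromo-1-(triisopropylsilyl)indol-3-yl]-1-(triisopropylsilyl)imidazole | Brc1ccc2c(-c3cn([Si](C(C)C)(C(C)C)C(C)C)cn3)cn([Si](C(C)C)(C(C)C)C(C)C)c2c1
F6 | step 3 | 4-[6-bromo-1-(triisopropylsilyl)indol-3-yl]-1H-imidazole | Brc1ccc2c(-c3c[nH]cn3)cn([Si](C(C)C)(C(C)C)C(C)C)c2c1
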